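Eunicellane numbering (C1–C17) is used for the target and for every intermediate. Compound numbers are those of the steps and of the compound list.

## Analysis of the target

The target is a tetracyclic eunicellane. A cyclohexane (ring A: C1, C10, C11, C12, C13, C14) is cis-fused along C1–C10 to a tetrahydrofuran (C1, C2, O, C9, C10); the same oxygen and C2–C9 belong to a nine-membered oxonene with a Z trisubstituted alkene at C6=C7, and a seven-membered lactone (C14–C15–C17(=O)–O–C3–C2–C1) ties the side chain of ring A to the oxonene. The eight stereocentres are (1S,2S,3S,9S,10R,11R,14R,15R): H1 and H10 are syn, H2 and H9 are syn to each other and anti to H1/H10, the C14 branch is trans to C2, and the C11 acetate lies on the face of ring A that carries C9 (C11 methyl syn to H10). C3 and C11 are both fully substituted carbinol carbons, one acylated within the lactone and one as an acetate, and C15 is an exocyclic centre α to the lactone carbonyl and therefore epimerisable by base. The tertiary acetate can ionise or eliminate under acid, the medium-ring alkene invites transannular attack and the lactone is base-labile, so the last steps must be close to neutral. The difficulties are the tertiary C11–O centre whose oxygen sits on the hindered face next to the ring fusion, the nine-membered ring with a trisubstituted alkene, and the remote C15 centre. The strategy rests on one feature: ring A is a p-menthane (methyl on C11, three-carbon branch C15–C16–C17 on C14), and the acetate sits on C11 directly beside C10, the atom through which ring A is bonded to C9, so a C10=C11 alkene can be nucleophilic at C10 and become cationic at C11 in one event.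

## Retrosynthetic reasoning

**Lactone C17–O bond.** 30 is opened between C17 and the oxygen on C3 and C17 is lowered to the alcohol level, giving diol 27. This bond goes first because the lactone makes C15 acidic and occupies the only other tertiary hydroxyl. With the C11 oxygen already acetylated, 27 has one primary and one tertiary hydroxyl, so the forward step only has to oxidise the primary one and let the tertiary one close onto it (through aldehyde 28 and lactol 29). 27 comes from the bis-silyl ether 26.

**C6=C7.** The alkene of 26 is cut to diene 25, which has a 2-methylallyl arm on C9 and a but-3-enyl arm on C3. The double bond is the only unfunctionalised stretch of the nine-membered ring, its Z geometry is dictated by the ring, and both arms sit cis on the tetrahydrofuran of 25. The forward reaction must close a nine-membered ring to a trisubstituted alkene, which calls for an active ruthenium carbene and dilution.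

**C9–C10 and C11–O (key disconnection).** In 25 the acetate oxygen on C11 and carbon C9 are bonded to neighbouring ring atoms on the same face. Removing both bonds returns a C10=C11 alkene in ring A and an acetate on C9, the α-acetoxy ether 22. This is the only cut that uses the p-menthane pattern of ring A directly. It makes the tetrahydrofuran and three stereocentres (C9, C10, C11) together and needs no acylation of a hindered tertiary alcohol, because the acetate is already in the molecule. Forward, a Lewis acid must ionise 22 to oxocarbenium ion 23, C10 must attack C9, and the acetate must return to cation 24 on the face it left from.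

**C9 acetal and acyl–oxygen bond.** 22 is the reduced and acetylated form of ester 20 (through aluminium hemiacetal 21), and 20 is the ester of secondary alcohol 17 with the β,γ-unsaturated acid 18 (activated as 19). Ester formation tolerates the crowded C2 hydroxyl far better than an acetal exchange would, and 18 brings C7, its methyl group, C8 and C9 in one commercial piece.

**C10 oxygen.** The C10=C11 alkene of 17 is traced to the C10 ketone of enone 14 by a reductive 1,3-transposition (tosylhydrazone 15, diazene 16). The ketone is needed for the next disconnection; removing it with migration of the double bond places the alkene where the key step needs it and turns C12 into a methylene group.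

**C1–C2.** An aldol disconnection of 14 gives ketone 6 and aldehyde 12. C1 is the α′-carbon of a carvone-type enone, whose enolate 13 reacts anti to the C14 substituent, and a cyclic enolate gives the anti aldol needed at C2. C3 arrives already set in 12.

**C15.** Ketone 6 is the silyl ether of alcohol 5, whose C15 centre comes from hydrogenation of allylic alcohol 4. 4 is reached from 1 by allylic chlorination (2) and exchange of chloride for oxygen (3). C14 is the stereocentre of 1 itself. Using up the side-chain alkene here means no other 1,1-disubstituted alkene competes with the metathesis partner later.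

**C4–C5.** Aldehyde 12 is made from the bis-silyl ether 10 of diol 9, and 9 from epoxide 7 by opening at its methylene carbon with the allyl nucleophile 8. The quaternary C3 centre is bought rather than made; an asymmetric one-carbon addition to a methyl ketone would have to tell a methyl from a primary alkyl group.

## Alternatives that were turned down

**Alternative 1: intramolecular Diels–Alder reaction across a preformed oxonene.**
- Disconnection: the C1–C10 and C13–C14 bonds of ring A, leading to the monocyclic oxonene A1 with a 2-methylbuta-1,3-dienyl group on C9 and a 3-oxobut-1-enyl group on C2.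
- Forward key step: heating A1 should bring the diene over the enone and give cycloadduct A2, closing ring A and, through C1–C10, the tetrahydrofuran in one operation.
- For it: the cycloaddition is suprafacial on both partners, so the H1/H10 cis fusion and the C14 configuration follow from alkene geometry and an exo transition state. Two rings and three stereocentres form at once, and the nine-membered ring is closed early on a flexible chain.
- Against it for this target: A2 still has a C11=C12 alkene and a C14 acetyl group. The tertiary acetate would need Markovnikov hydration of a trisubstituted alkene beside the C6=C7 alkene, with oxygen on the face syn to C9 that external reagents avoid. The acetyl group would have to be methylenated and reduced at C15 under reagent control on a late tricycle. A1 also needs C2, C3 and C9 set on an open chain, which makes the linear sequence long.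
- Comparison: the cycloaddition is better understood and more predictable than the Prins step chosen here, and that point goes to Alternative 1. The chosen route offers instead that C11–O, C14 and C15 are in place when the core forms, that C14 comes from the chiral pool, and that fewer steps follow the key step.

**Alternative 2: De Mayo two-carbon insertion into a bridged diketone.**
- Disconnection: the C3–C4 and C5–C6 bonds, i.e. excision of C4–C5, leading to the bridged seven-membered 1,3-diketone A3 (carbonyls at C3 and C7, C6 between them).
- Forward key step: the enol of A3 is irradiated with a C2 alkene; [2+2] photocycloaddition and retro-aldol opening of the cyclobutanol give the nine-membered 3,7-dione A4.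
- For it: the medium ring is made by ring expansion rather than end-to-end closure, so no high dilution is needed and no trisubstituted alkene has to be forced into a ring. Both enol tautomers of A3 lead to the same 1,5-diketone.
- Against it: A4 has neither the C3 methyl carbinol centre nor the C7 methyl group nor the C6=C7 alkene. Two ketones that differ only in their distance from the ether carbons must be told apart, methyl must be added to C3 with facial control, and C7 must become a Z alkene at C6=C7 rather than C7=C8 or exocyclic. A3 is itself an advanced tricycle that already needs the C11 tertiary oxygen with the right configuration, and the silyl group on that oxygen must later be exchanged for acetate on a hindered tertiary alcohol.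
- Comparison: the ring expansion is less sensitive to conformation and catalyst than metathesis to a trisubstituted alkene, and is stronger on that point. The chosen route offers instead an alkene whose position and geometry are fixed by the metathesis partners, a C3 centre taken from an enantiopure epoxide, and far fewer operations after the key step.

**Alternative 3: Ramberg–Bäcklund contraction of a ten-membered cyclic sulfone.**
- Disconnection: the C6=C7 double bond, replaced by a sulfonyl bridge in the ten-membered sulfone A5.
- Forward key step: α-halogenation in situ, 1,3-elimination to the episulfone and extrusion of the sulfonyl bridge contract the ring to oxonene A6.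
- For it: the large ring is closed by carbon–sulfur bond formation, which is easier than carbon–carbon closure of a nine-membered ring. The contraction needs no transition metal, is indifferent to alkene substitution, and can only give the Z alkene in this ring.
- Against it: it answers only the C6=C7 bond. The tetrahydrofuran-fused ring A with its C11 oxygen must be made some other way first, so the hard problem stays open. Sulfide closure at a secondary C7 carbon, oxidation and contraction are at least three operations where metathesis is one, the conditions are strongly basic, and A6 again carries a silyl ether at C11 that must be exchanged for acetate late.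
- Comparison: as a way to the alkene it is as strong as or stronger than metathesis when closure to a trisubstituted medium-ring alkene is slow. The chosen route offers a one-step closure on a diene (25) preorganised by the cis-2,5-disubstituted tetrahydrofuran and, above all, a construction of the core, which this alternative lacks.

Key step: step 13

## Assumptions

- Step 3: one enantiomer of Ru(OAc)2(BINAP) is assumed to add hydrogen to the face of the allylic alcohol unit of 4 that gives (15R); a calibration run settles the choice.
- Compound 22 is formed as both epimers at the acetal carbon C9; one is drawn, and both ionise to the same cation.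

## Route

Step 1
Reactants: 1 (R)-carvone
Product: 2 (5R)-5-(3-chloroprop-1-en-2-yl)-2-methylcyclohex-2-en-1-one
Conditions: Ca(OCl)2, solid CO2, CH2Cl2–H2O, 0 °C
Reagents that add atoms: calcium hypochlorite, [Ca+2].[O-]Cl.[O-]Cl
Why: Ene-type allylic chlorination by hypochlorous acid, which attacks only the electron-rich 1,1-disubstituted alkene and leaves the enone alone; C14 is not touched.

Step 2
Reactants: 2 (5R)-5-(3-chloroprop-1-en-2-yl)-2-methylcyclohex-2-en-1-one
Product: 4 (5R)-5-(3-hydroxyprop-1-en-2-yl)-2-methylcyclohex-2-en-1-one, via allylic acetate 3 (not isolated)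
Conditions: KOAc, Bu4NI (cat.), DMF, 60 °C; then K2CO3 (cat.), MeOH, 0 °C
Reagents that add atoms: potassium acetate, CC(=O)[O-].[K+]
Why: Displacement of the primary allylic chloride by acetate (direct or allylic attack gives the same product) followed by transesterification with methanol; the mild carbonate should not disturb the enone.

Step 3
Reactants: 4 (5R)-5-(3-hydroxyprop-1-en-2-yl)-2-methylcyclohex-2-en-1-one
Product: 5 (5R)-5-[(2R)-1-hydroxypropan-2-yl]-2-methylcyclohex-2-en-1-one
Conditions: H2 (30 atm), Ru(OAc)2(BINAP) (1 mol %, the one enantiomer that leads to 15R), MeOH, 25 °C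
Reagents that add atoms: none
Why: Hydroxyl-directed asymmetric hydrogenation of an allylic alcohol by the ruthenium–BINAP dicarboxylate, which reduces only the alkene held through the alkoxide and so should spare the enone; the ligand, not the remote C14 centre, is expected to fix C15 as R.

Step 4
Reactants: 5 (5R)-5-[(2R)-1-hydroxypropan-2-yl]-2-methylcyclohex-2-en-1-one
Product: 6 (5R)-5-[(2R)-1-(tert-butyldiphenylsilyloxy)propan-2-yl]-2-methylcyclohex-2-en-1-one
Conditions: TBDPSCl, imidazole, DMF, 0 → 23 °C
Reagents that add atoms: tert-butyl(chloro)diphenylsilane, CC(C)(C)[Si](Cl)(c1ccccc1)c1ccccc1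
Why: Standard silylation of a primary alcohol; the robust silyl ether survives enolate, hydride and Lewis-acid steps and is removed together with the triethylsilyl group in step 15.

Step 5
Reactants: 7 (R)-2-methylglycidol; 8 allylmagnesium chloride
Product: 9 (2S)-2-methylhex-5-ene-1,2-diol
Conditions: 8 (2.5 equiv), CuI (10 mol %), THF, −30 → 0 °C; aq. NH4Cl
Reagents that add atoms: none
Why: Copper-catalysed SN2 opening of the 2,2-disubstituted epoxide at its CH2 terminus by the Grignard reagent (one equivalent is spent on the hydroxyl); the quaternary centre is not involved, so its configuration is retained and only the descriptor changes from R to S.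

Step 6
Reactants: 9 (2S)-2-methylhex-5-ene-1,2-diol
Product: 10 (2S)-2-methyl-1,2-bis(triethylsilyloxy)hex-5-ene
Conditions: TESOTf (2.4 equiv), 2,6-lutidine, CH2Cl2, −78 → 0 °C
Reagents that add atoms: triethylsilyl trifluoromethanesulfonate, CC[Si](CC)(CC)OS(=O)(=O)C(F)(F)F
Why: The silyl triflate silylates the tertiary as well as the primary hydroxyl; bis-silylation avoids handling a free α-hydroxy aldehyde later.

Step 7
Reactants: 10 (2S)-2-methyl-1,2-bis(triethylsilyloxy)hex-5-ene
Product: 12 (2S)-2-methyl-2-(triethylsilyloxy)hex-5-enal, via alkoxysulfonium chloride 11 (not isolated)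
Conditions: (COCl)2, DMSO, CH2Cl2, −78 → −30 °C; Et3N, −78 → 0 °C
Reagents that add atoms: none
Why: Under Swern conditions the unhindered primary triethylsilyl ether is attacked by the chlorosulfonium salt and oxidised directly to the aldehyde, while the tertiary silyl ether is too hindered to react; the aldehyde has no α-hydrogen and cannot epimerise.

Step 8
Reactants: 6 (5R)-5-[(2R)-1-(tert-butyldiphenylsilyloxy)propan-2-yl]-2-methylcyclohex-2-en-1-one; 12 (2S)-2-methyl-2-(triethylsilyloxy)hex-5-enal
Product: 14 (5S,6R)-5-[(2R)-1-(tert-butyldiphenylsilyloxy)propan-2-yl]-6-[(1S,2S)-1-hydroxy-2-methyl-2-(triethylsilyloxy)hex-5-en-1-yl]-2-methylcyclohex-2-en-1-one, via lithium dienolate 13 (not isolated)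
Conditions: LiN(i-Pr)2, THF, −78 °C; 12, −78 °C; AcOH, −78 °C
Reagents that add atoms: none
Why: Kinetic deprotonation at C1 (α′) gives the cross-conjugated lithium dienolate, which adds to the aldehyde through a closed chair (Zimmerman–Traxler) transition state. Attack anti to the C14 side chain sets C1, and the fixed E(O) geometry of the cyclic enolate with the tertiary alkyl group of the aldehyde equatorial sets C2 (anti aldol). C3 comes in with 12, whose own facial bias (methyl against a primary alkyl group) is too small to override the enolate.

Step 9
Reactants: 14 anti-aldol adduct (1R,2S,3S,14S,15R)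
Product: 15 C10 p-toluenesulfonylhydrazone of 14
Conditions: TsNHNH2, EtOH–THF, 45 °C
Reagents that add atoms: p-toluenesulfonyl hydrazide, Cc1ccc(cc1)S(=O)(=O)NN
Why: Condensation of the conjugated ketone with the sulfonyl hydrazide under near-neutral conditions; the β-hydroxyl and both silyl ethers are inert and no stereocentre is formed.

Step 10
Reactants: 15 C10 p-toluenesulfonylhydrazone of 14
Product: 17 (1S,2S)-1-{(1S,6S)-6-[(2R)-1-(tert-butyldiphenylsilyloxy)propan-2-yl]-3-methylcyclohex-2-en-1-yl}-2-methyl-2-(triethylsilyloxy)hex-5-en-1-ol, via allylic diazene 16 (not isolated)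
Conditions: catecholborane, CHCl3, 0 °C; NaOAc·3H2O, 60 °C
Reagents that add atoms: none
Why: Catecholborane reduces the C=N bond of the unsaturated tosylhydrazone in the 1,2-sense, acetate triggers loss of sulfinate, and the allylic diazene loses N2 by a retro-ene hydrogen shift that places hydrogen on C12 and the double bond at C10=C11 (reductive 1,3-transposition). C1 never becomes trigonal, and the terminal alkene is not hydroborated at this temperature.

Step 11
Reactants: 17 homoallylic alcohol (1S,2S,3S,14S,15R); 18 3-methylbut-3-enoic acid
Product: 20 3-methylbut-3-enoate of 17 at the C2 oxygen, via O-acylisourea 19 (not isolated)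
Conditions: DCC, DMAP (10 mol %), CH2Cl2, 0 → 23 °C
Reagents that add atoms: none
Why: Carbodiimide/DMAP (Steglich) esterification of the hindered secondary hydroxyl; low temperature and only catalytic DMAP are used to keep the β,γ-unsaturated acyl group from moving into conjugation.

Step 12
Reactants: 20 3-methylbut-3-enoate of 17
Product: 22 α-acetoxy ether C2–O–C9H(OAc)–CH2–C(CH3)=CH2 (both C9 epimers), via aluminium hemiacetal 21 (not isolated)
Conditions: i-Bu2AlH, CH2Cl2, −78 °C; pyridine, DMAP, Ac2O, −78 → −20 °C
Reagents that add atoms: acetic anhydride, CC(=O)OC(C)=O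
Why: Reductive acetylation of an ester: the hydride adds once at −78 °C and the aluminium hemiacetal is acetylated in the flask before it can collapse to the aldehyde; the silyl ethers and alkenes are unaffected.

Step 13
Reactants: 22 α-acetoxy ether (both C9 epimers)
Product: 25 (1S,2S,3S,9S,10R,11R,14S,15R)-11-acetoxy cis-fused hexahydroisobenzofuran with 2-methylprop-2-enyl on C9 and (2S)-2-(triethylsilyloxy)hex-5-en-2-yl on C2 and (2R)-1-(tert-butyldiphenylsilyloxy)propan-2-yl on C14, via oxocarbenium ion pair 23 (not isolated), via C11 carbocation 24 (not isolated)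
Conditions: BF3·OEt2 (1.2 equiv), toluene–hexane, −78 °C; Et3N quench
Reagents that add atoms: none
Why: Proposed new method: BF3·OEt2 ionises either C9 epimer of 22 to the E oxocarbenium ion 23, which in the hydrocarbon medium stays paired with acetoxytrifluoroborate; C10 of the trisubstituted alkene bonds to C9 and leaves the tertiary cation 24, and the acetate that left C9 is meant to collapse onto C11 before the ion pair separates, so that the Lewis acid is released and nothing is added or lost. The closest known reaction type is the Lewis-acid Prins cyclisation of α-acetoxy ethers, which gives tetrahydrofurans when a trisubstituted alkene places the cation outside the new ring and in which return of the counter-ion within a contact ion pair is known for bromide; face-selective return of acetate to a cation one carbon away from the ionised centre has not been shown. The tetrahydrofuran closes 5-exo-trig with respect to the alkene (5-endo with respect to the C=O+ bond); closure through C11 to a six-membered ring is disfavoured because it would leave a secondary cation at C10 and build a quaternary carbon. C9 is set by the E geometry of 23 and an envelope transition state with the C3 and C8 substituents pseudo-equatorial, which gives the 2,5-cis ring (H2 and H9 syn). C10 is set by the three-atom tether from C1, which lets C9 reach only the alkene face that carries C2, hence the cis ring fusion. C11 is the open point: the target needs oxygen syn to C9, whereas a free nucleophile would enter axially, anti to the new C9–C10 bond, and the only element in the substrate that works for the syn face is the position of the departed acetate, which lies below C9 on that face. The step therefore needs regioselectivity (secured by the methyl group on C11), chemoselectivity over the 2-methylallyl alkene (only C10 can reach C9 in a five-membered ring) and syn facial selectivity at C11 (sought through low temperature, low polarity and the absence of any other nucleophile such as halide or added acetic acid).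

Step 14
Reactants: 25 11-acetoxy hexahydroisobenzofuran diene
Product: 26 (1S,2S,3S,9S,10R,11R,14S,15R,6Z)-11-acetoxy-17-(tert-butyldiphenylsilyloxy)-2,9-epoxy-3-(triethylsilyloxy)eunicell-6-ene
Conditions: second-generation Grubbs catalyst RuCl2(=CHPh)(PCy3)(H2IMes) (10 mol %), CH2Cl2 (1 mM), 40 °C
Reagents that add atoms: none
Why: Ring-closing metathesis between the monosubstituted and the 1,1-disubstituted alkene; the two arms are cis on the tetrahydrofuran and C3 is fully substituted, which favours closure, and the nine-membered ring can hold the trisubstituted alkene only as Z.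

Step 15
Reactants: 26 silyl-protected tricyclic oxonene
Product: 27 (1S,2S,3S,9S,10R,11R,14S,15R,6Z)-11-acetoxy-2,9-epoxyeunicell-6-ene-3,17-diol
Conditions: HF·pyridine, pyridine, THF, 0 → 23 °C
Reagents that add atoms: none
Why: Fluoride cleaves the tertiary triethylsilyl and the primary tert-butyldiphenylsilyl ether; the pyridine-buffered medium should leave the tertiary acetate and the ring alkene untouched.

Step 16
Reactants: 27 3,17-diol
Product: 30 target CNP0332402.2 (1S,2S,3S,9S,10R,11R,14R,15R,6Z)-11-acetoxy-2,9-epoxyeunicell-6-en-17,3-olide, via C17 aldehyde 28 (not isolated), via lactol 29 (not isolated)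
Conditions: TEMPO (20 mol %), PhI(OAc)2 (3 equiv), CH2Cl2, 23 °C
Reagents that add atoms: none
Why: Oxidative lactonisation: the oxoammonium species oxidises only the primary alcohol to the aldehyde, the C3 hydroxyl held close by the tricycle closes the seven-membered lactol, and the lactol is oxidised on to the lactone. The medium is not basic, so C15 next to the new carbonyl should keep its configuration.

## Compound list

1 | (R)-carvone | CC1=CC[C@H](CC1=O)C(C)=C | starting material
2 | (5R)-5-(3-chloroprop-1-en-2-yl)-2-methylcyclohex-2-en-1-one | CC1=CC[C@H](CC1=O)C(CCl)=C | intermediate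
3 | 2-[(1R)-4-methyl-5-oxocyclohex-3-en-1-yl]prop-2-en-1-yl acetate | CC1=CC[C@H](CC1=O)C(COC(C)=O)=C | intermediate
4 | (5R)-5-(3-hydroxyprop-1-en-2-yl)-2-methylcyclohex-2-en-1-one | CC1=CC[C@H](CC1=O)C(CO)=C | intermediate
5 | (5R)-5-[(2R)-1-hydroxypropan-2-yl]-2-methylcyclohex-2-en-1-one | CC1=CC[C@H](CC1=O)[C@@H](C)CO | intermediate
6 | (5R)-5-[(2R)-1-(tert-butyldiphenylsilyloxy)propan-2-yl]-2-methylcyclohex-2-en-1-one | CC1=CC[C@H](CC1=O)[C@@H](C)CO[Si](c2ccccc2)(c2ccccc2)C(C)(C)C | intermediate
7 | (R)-2-methylglycidol, [(2R)-2-methyloxiran-2-yl]methanol | OC[C@]1(C)CO1 | starting material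
8 | allylmagnesium chloride | C=CC[Mg]Cl | starting material
9 | (2S)-2-methylhex-5-ene-1,2-diol | OC[C@](C)(CCC=C)O | intermediate
10 | (2S)-2-methyl-1,2-bis(triethylsilyloxy)hex-5-ene | CC[Si](CC)(CC)OC[C@](C)(CCC=C)O[Si](CC)(CC)CC | intermediate
11 | dimethyl{[(2S)-2-methyl-2-(triethylsilyloxy)hex-5-en-1-yl]oxy}sulfonium chloride | C[S+](C)OC[C@](C)(CCC=C)O[Si](CC)(CC)CC.[Cl-] | intermediate
12 | (2S)-2-methyl-2-(triethylsilyloxy)hex-5-enal | O=C[C@](C)(CCC=C)O[Si](CC)(CC)CC | intermediate
13 | lithium dienolate of 6 (C1=C10 enolate, C14 and C15 as in 6) | CC1=CC[C@H](C=C1O[Li])[C@@H](C)CO[Si](c2ccccc2)(c2ccccc2)C(C)(C)C | intermediate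
14 | (5S,6R)-5-[(2R)-1-(tert-butyldiphenylsilyloxy)propan-2-yl]-6-[(1S,2S)-1-hydroxy-2-methyl-2-(triethylsilyloxy)hex-5-en-1-yl]-2-methylcyclohex-2-en-1-one; eunicellane (1R,2S,3S,14S,15R) | CC1=CC[C@@H]([C@@H](C)CO[Si](c2ccccc2)(c2ccccc2)C(C)(C)C)[C@H]([C@H](O)[C@](C)(CCC=C)O[Si](CC)(CC)CC)C1=O | intermediate
15 | C10 p-toluenesulfonylhydrazone of 14 | CC1=CC[C@@H]([C@@H](C)CO[Si](c2ccccc2)(c2ccccc2)C(C)(C)C)[C@H]([C@H](O)[C@](C)(CCC=C)O[Si](CC)(CC)CC)C1=NNS(=O)(=O)c3ccc(C)cc3 | intermediate
16 | allylic diazene (C10–N=NH) derived from 15 | CC1=CC[C@@H]([C@@H](C)CO[Si](c2ccccc2)(c2ccccc2)C(C)(C)C)[C@H]([C@H](O)[C@](C)(CCC=C)O[Si](CC)(CC)CC)C1N=N | intermediate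
17 | (1S,2S)-1-{(1S,6S)-6-[(2R)-1-(tert-butyldiphenylsilyloxy)propan-2-yl]-3-methylcyclohex-2-en-1-yl}-2-methyl-2-(triethylsilyloxy)hex-5-en-1-ol; eunicellane (1S,2S,3S,14S,15R) | CC1=C[C@@H]([C@H](O)[C@](C)(CCC=C)O[Si](CC)(CC)CC)[C@H]([C@@H](C)CO[Si](c2ccccc2)(c2ccccc2)C(C)(C)C)CC1 | intermediate
18 | 3-methylbut-3-enoic acid | C=C(C)CC(=O)O | starting material
19 | O-acylisourea from 18 and dicyclohexylcarbodiimide | C=C(C)CC(=O)OC(=NC1CCCCC1)NC1CCCCC1 | intermediate
20 | 3-methylbut-3-enoate of 17 (ester on the C2 oxygen) | CC1=C[C@@H]([C@H](OC(=O)CC(C)=C)[C@](C)(CCC=C)O[Si](CC)(CC)CC)[C@H]([C@@H](C)CO[Si](c2ccccc2)(c2ccccc2)C(C)(C)C)CC1 | intermediate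
21 | diisobutylaluminium hemiacetal of 20 (C9–O–Al) | CC1=C[C@@H]([C@H](OC(O[Al](CC(C)C)CC(C)C)CC(C)=C)[C@](C)(CCC=C)O[Si](CC)(CC)CC)[C@H]([C@@H](C)CO[Si](c2ccccc2)(c2ccccc2)C(C)(C)C)CC1 | intermediate
22 | α-acetoxy ether C2–O–C9H(OAc)–CH2–C(CH3)=CH2 of 17 (both C9 epimers, one drawn) | CC1=C[C@@H]([C@H](O[C@H](OC(C)=O)CC(C)=C)[C@](C)(CCC=C)O[Si](CC)(CC)CC)[C@H]([C@@H](C)CO[Si](c2ccccc2)(c2ccccc2)C(C)(C)C)CC1 | intermediate
23 | E oxocarbenium ion C2–O+=C9H–C8 paired with acetoxytrifluoroborate | CC1=C[C@@H]([C@H](/[O+]=C/CC(C)=C)[C@](C)(CCC=C)O[Si](CC)(CC)CC)[C@H]([C@@H](C)CO[Si](c2ccccc2)(c2ccccc2)C(C)(C)C)CC1.CC(=O)O[B-](F)(F)F | intermediate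
24 | tertiary C11 carbocation of the cis-fused hexahydroisobenzofuran paired with acetoxytrifluoroborate | C[C+]1CC[C@@H]([C@@H](C)CO[Si](c2ccccc2)(c2ccccc2)C(C)(C)C)[C@H]3[C@@H]1[C@H](CC(C)=C)O[C@@H]3[C@](C)(CCC=C)O[Si](CC)(CC)CC.CC(=O)O[B-](F)(F)F | intermediate
25 | (1S,2S,3S,9S,10R,11R,14S,15R)-11-acetoxy hexahydroisobenzofuran with 2-methylprop-2-enyl on C9, (2S)-2-(triethylsilyloxy)hex-5-en-2-yl on C2 and (2R)-1-(tert-butyldiphenylsilyloxy)propan-2-yl on C14 | CC(=O)O[C@]1(C)CC[C@@H]([C@@H](C)CO[Si](c2ccccc2)(c2ccccc2)C(C)(C)C)[C@H]3[C@@H]1[C@H](CC(C)=C)O[C@@H]3[C@](C)(CCC=C)O[Si](CC)(CC)CC | intermediate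
26 | (1S,2S,3S,9S,10R,11R,14S,15R,6Z)-11-acetoxy-17-(tert-butyldiphenylsilyloxy)-2,9-epoxy-3-(triethylsilyloxy)eunicell-6-ene | CC(=O)O[C@]1(C)CC[C@@H]([C@@H](C)CO[Si](c2ccccc2)(c2ccccc2)C(C)(C)C)[C@H]3[C@@H]1[C@@H]1C/C(C)=C\CC[C@](C)(O[Si](CC)(CC)CC)[C@H]3O1 | intermediate
27 | (1S,2S,3S,9S,10R,11R,14S,15R,6Z)-11-acetoxy-2,9-epoxyeunicell-6-ene-3,17-diol | CC(=O)O[C@]1(C)CC[C@@H]([C@@H](C)CO)[C@H]3[C@@H]1[C@@H]1C/C(C)=C\CC[C@](C)(O)[C@H]3O1 | intermediate
28 | C17 aldehyde of 27 (C3 hydroxyl free) | CC(=O)O[C@]1(C)CC[C@@H]([C@@H](C)C=O)[C@H]3[C@@H]1[C@@H]1C/C(C)=C\CC[C@](C)(O)[C@H]3O1 | intermediate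
29 | seven-membered lactol (C17 hemiacetal with the C3 oxygen) | CC(=O)O[C@]1(C)CC[C@@H]2[C@H]3[C@@H]1[C@@H]1C/C(C)=C\CC[C@](C)(OC(O)[C@@H]2C)[C@H]3O1 | intermediate
30 | CNP0332402.2, (1S,2S,3S,9S,10R,11R,14R,15R,6Z)-11-acetoxy-2,9-epoxyeunicell-6-en-17,3-olide | CC(=O)O[C@]1(C)CC[C@@H]2[C@H]3[C@@H]1[C@@H]1C/C(C)=C\CC[C@](C)(OC(=O)[C@@H]2C)[C@H]3O1 | target

## Step count and least certain steps

Total: 16 steps. Longest linear sequence: 13 steps (from 1 through steps 1–4 and 8–16); the aldehyde branch (steps 5–7) joins at step 8.

**Step 13 (key step, proposed new method).** The ion pair may separate before it collapses. The C11 cation would then be quenched from the open face anti to C9, lose a proton from C12 or the methyl group, take up fluoride, or be attacked by the 2-methylallyl alkene. Each of these is the stereoelectronically or sterically normal course, whereas syn return relies only on proximity.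

Fallback (known reactions, oxygen tethered to C9), from 17 back to 25:
- Conjugate addition of the C2 hydroxyl of 17 to but-3-yn-2-one (PMe3 cat., CH2Cl2) gives the (E)-β-alkoxy enone F1.
- With Me2AlCl (CH2Cl2, −78 → 0 °C) the enone acts as a 1-oxadiene (O=C7–C8=C9) in an intramolecular hetero-Diels–Alder reaction with inverse electron demand onto the C10=C11 alkene. C9–C10 and O–C11 form on the same alkene face and give the dihydropyran F2; the oxygen on C11 is syn to C9 by construction.
- Mild aqueous acid (oxalic acid, wet THF) hydrolyses the enol ether to the hydroxy ketone F3.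
- Wittig methylenation (Ph3P=CH2, THF) gives the tertiary alcohol F4.
- Acetylation (Ac2O, Et3N, DMAP, 40 °C) returns to 25.

**Step 3.** Facial discrimination of a 1,1-disubstituted alkene by the catalyst may be insufficient, and the allylic alcohol may isomerise to the aldehyde at low hydrogen pressure.

Fallback (carboxylate instead of hydroxyl as directing group), from 4 back to 5:
- MnO2 oxidises 4 to the enal F5.
- NaClO2/NaH2PO4/2-methylbut-2-ene gives the acrylic acid F6.
- Hydrogenation with Ru(OAc)2[(R)-BINAP], by analogy with 2-arylacrylic acids, should give the (R)-acid F7.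
- BH3·THF at 0 °C reduces the acid faster than the conjugated ketone and returns to 5.

**Step 8.** The lithium aldolate may equilibrate by retro-aldol reaction, and the anti/syn preference at C2 may erode because the aldehyde is slightly mismatched.

Fallback (boron enolate, tighter transition state), from 6 and 12 back to 14:
- c-Hex2BCl/Et3N (Et2O, −78 → 0 °C) converts 6 into the dicyclohexylboron dienolate F8.
- Addition of 12 at −78 °C through a tighter chair gives the boron aldolate F9.
- Oxidative work-up (H2O2, pH 7 buffer, MeOH) returns to 14.

**Step 14.** Closure to a trisubstituted alkene in a nine-membered ring next to the fully substituted C3 may be slower than intermolecular metathesis of the monosubstituted alkene, leading to oligomerisation.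

Fallback (lactone closed first, so the two arms are held together), from 25 directly to 30:
- HF·pyridine desilylates 25 to the diene diol F10.
- TEMPO/PhI(OAc)2 gives the diene lactone F11.
- Ring-closing metathesis with the same second-generation Grubbs catalyst gives 30.

**Step 16.** Closure of the seven-membered lactol onto a tertiary hydroxyl may be incomplete, so the aldehyde lingers and C15 may epimerise or the aldehyde may be over-oxidised without cyclising.

Fallback (acyl activation instead of lactol oxidation), from 27 to 30:
- Dess–Martin periodinane oxidises 27 to the 28/29 mixture.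
- NaClO2/NaH2PO4/2-methylbut-2-ene gives the hydroxy acid F12.
- Yamaguchi lactonisation (2,4,6-trichlorobenzoyl chloride, Et3N; DMAP, toluene, 80 °C) closes the ring to 30.

## Further compounds

F1 | step 13 | (E)-4-alkoxybut-3-en-2-one carrying the C2 oxygen of 17 | CC1=C[C@@H]([C@H](O/C=C/C(C)=O)[C@](C)(CCC=C)O[Si](CC)(CC)CC)[C@H]([C@@H](C)CO[Si](c2ccccc2)(c2ccccc2)C(C)(C)C)CC1
F2 | step 13 | dihydropyran-fused hexahydroisobenzofuran (C11–O–C7(CH3)=C8H–C9) | C[C@@]12CC[C@@H]([C@@H](C)CO[Si](c4ccccc4)(c4ccccc4)C(C)(C)C)[C@H]3[C@@H]1[C@H](C=C(C)O2)O[C@@H]3[C@](C)(CCC=C)O[Si](CC)(CC)CC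
F3 | step 13 | C11 tertiary alcohol with a 2-oxopropyl group on C9 | C[C@@]1(O)CC[C@@H]([C@@H](C)CO[Si](c2ccccc2)(c2ccccc2)C(C)(C)C)[C@H]3[C@@H]1[C@H](CC(C)=O)O[C@@H]3[C@](C)(CCC=C)O[Si](CC)(CC)CC
F4 | step 13 | C11 tertiary alcohol with a 2-methylprop-2-enyl group on C9 (25 without the acetyl group) | C[C@@]1(O)CC[C@@H]([C@@H](C)CO[Si](c2ccccc2)(c2ccccc2)C(C)(C)C)[C@H]3[C@@H]1[C@H](CC(C)=C)O[C@@H]3[C@](C)(CCC=C)O[Si](CC)(CC)CC
F5 | step 3 | (5R)-2-methyl-5-(3-oxoprop-1-en-2-yl)cyclohex-2-en-1-one | CC1=CC[C@H](CC1=O)C(C=O)=C
F6 | step 3 | 2-[(1R)-4-methyl-5-oxocyclohex-3-en-1-yl]prop-2-enoic acid | CC1=CC[C@H](CC1=O)C(=C)C(=O)O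
F7 | step 3 | (2R)-2-[(1R)-4-methyl-5-oxocyclohex-3-en-1-yl]propanoic acid | CC1=CC[C@H](CC1=O)[C@@H](C)C(=O)O
F8 | step 8 | dicyclohexylboron dienolate of 6 | CC1=CC[C@H](C=C1OB(C2CCCCC2)C2CCCCC2)[C@@H](C)CO[Si](c3ccccc3)(c3ccccc3)C(C)(C)C
F9 | step 8 | dicyclohexylboron aldolate of 14 | CC1=CC[C@@H]([C@@H](C)CO[Si](c2ccccc2)(c2ccccc2)C(C)(C)C)[C@H]([C@H](OB(C3CCCCC3)C3CCCCC3)[C@](C)(CCC=C)O[Si](CC)(CC)CC)C1=O
F10 | step 14 | diene diol (25 without its silyl groups) | CC(=O)O[C@]1(C)CC[C@@H]([C@@H](C)CO)[C@H]3[C@@H]1[C@H](CC(C)=C)O[C@@H]3[C@](C)(CCC=C)O
F11 | step 14 | diene lactone (17,3-olide with open oxonene) | CC(=O)O[C@]1(C)CC[C@@H]2[C@H]3[C@@H]1[C@H](CC(C)=C)O[C@@H]3[C@](C)(CCC=C)OC(=O)[C@@H]2C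
F12 | step 16 | 3-hydroxy C17 carboxylic acid (seco acid of 30) | CC(=O)O[C@]1(C)CC[C@@H]([C@@H](C)C(=O)O)[C@H]3[C@@H]1[C@@H]1C/C(C)=C\CC[C@](C)(O)[C@H]3O1
A1 | alternative 1 | oxonene with (E)-2-methylbuta-1,3-dienyl on C9 and (E)-3-oxobut-1-enyl on C2 | C=C/C(C)=C/[C@@H]1C/C(C)=C\CC[C@](C)(O[Si](CC)(CC)CC)[C@H](/C=C/C(C)=O)O1
A2 | alternative 1 | tricyclic cycloadduct (C11=C12 alkene, acetyl on C14) | CC1=CC[C@@H](C(C)=O)[C@H]3[C@@H]1[C@@H]1C/C(C)=C\CC[C@](C)(O[Si](CC)(CC)CC)[C@H]3O1
A3 | alternative 2 | bridged seven-membered 3,7-diketone (C6 between the carbonyls) | CC[Si](CC)(CC)O[C@]1(C)CC[C@@H]([C@@H](C)CO[Si](C)(C)C(C)(C)C)[C@H]3[C@@H]1[C@@H]1CC(=O)CC(=O)[C@H]3O1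
A4 | alternative 2 | bridged nine-membered 3,7-dione | CC[Si](CC)(CC)O[C@]1(C)CC[C@@H]([C@@H](C)CO[Si](C)(C)C(C)(C)C)[C@H]3[C@@H]1[C@@H]1CC(=O)CCCC(=O)[C@H]3O1
A5 | alternative 3 | ten-membered cyclic sulfone with the sulfonyl group between C6 and C7 | CC[Si](CC)(CC)O[C@]1(C)CC[C@@H]([C@@H](C)CO[Si](C)(C)C(C)(C)C)[C@H]3[C@@H]1[C@@H]1CC(C)S(=O)(=O)CCC[C@](C)(O[Si](CC)(CC)CC)[C@H]3O1
A6 | alternative 3 | silyl-protected tricyclic oxonene with the Z C6=C7 alkene | CC[Si](CC)(CC)O[C@]1(C)CC[C@@H]([C@@H](C)CO[Si](C)(C)C(C)(C)C)[C@H]3[C@@H]1[C@@H]1C/C(C)=C\CC[C@](C)(O[Si](CC)(CC)CC)[C@H]3O1
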